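In this flask target falls back to substrate and dissolved gas by the reverse of step 2 with a half-life of 4.79 s, shorter than the 48.4 s step 3 needs to halve it at saturated gas.

    gas phase ⇌ dissolved gas, rate k1*(csat - [dissolved gas]) (k1 = 0.0174 s⁻¹, csat = 3.9 mM)
    substrate + dissolved gas ⇌ target (K2 = 66.4 M⁻¹, k2 = 9.61 M⁻¹ s⁻¹)
    dissolved gas + target → over-reacted product (k3 = 3.67 M⁻¹ s⁻¹)
    dissolved gas + protic impurity → quenched reagent (k4 = 26.7 M⁻¹ s⁻¹)
    substrate ⇌ dormant form (K5 = 2.28, k5 = 0.00711 s⁻¹)

substrate 0.050 M; gas phase 3.9 mM (held); protic impurity 2.50 mM; time 10 min

1. how much target there is at 10 min, in percent of the substrate charged
2. the change that raises the amount of target at 10 min, in percent of the substrate charged most ("none" if none brings more than 2 percentage points) (winter / noon / none)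
3. amount of target at 10 min, in percent of the substrate charged, after noon

- winter: doubling the transfer coefficient of step 1, all else as stated
- noon: doubling the saturation concentration of gas phase, all else as stated

- at the start none of the gas is dissolved
- run time (flask): 10 min

So I treat step 2 as a pre-equilibrium, with target per free substrate equal to its equilibrium constant times the dissolved gas. At saturation that product is 0.259, my holding ratio: parts of target per part of free substrate in a saturated solution.

But the substrate is not all free. Step 5 relaxes with a half-life of 1.13 min, shorter than 10 min, and at its equilibrium the dormant form takes 2.28 parts per part of substrate, so the target's share of the pool is 7.32 %.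

Is the impurity a worry? Its charge is 5.00 % of the substrate charged, and step 1 at full pull delivers that much gas in 0.614 min, shorter than the run, so I set it aside as a delay.

Nor is the solution saturated. With target at that share, step 3 pulls against step 1 and the balance leaves the gas at 56.4 % of saturation, which lowers the share to 4.27 %. That overcorrects, since a second pass puts the gas at 69.0 %. The gas level of this balance lies between the two passes; I reckon on with the lower one, and by this estimate step 3 at that level drains 18.7 % of the pool by 10 min, so I commit to 3.47 % of the charge.

The same reckoning gives 3.86 % for winter. For noon the holding ratio doubles and I get 3.96 %. Each gain is less than 2 percentage points, so my choice is none.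

The forecast gives 4.1 %, none and 3.9 %, saying “the two effects nearly cancel”. Its first figure stands above mine, and its noon figure lies below its first, while my noon figure lies above my first.

The flask gives 3.34 %, none and 3.71 %, with gains of 0.18 points for winter and 0.37 points for noon. The forecast's choice would fail if a change brought more than 2 points. In the flask at 10.0 min the gas stands at 58.9 % of saturation, so the holding ratio scales to 0.152, and the reading of target per substrate is 0.144. In the neighbouring flask read at 25 min, the gas at 64.8 % scales it to 0.168, and target 2.58 % over substrate 16.3 % reads 0.158.

The constants used here are invented; the flask was simulated.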